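In the east and south-west runs, D and X together hold 52.1 % and 69.9 % of the E charged at the earliest readings and 49.9 % and 69.0 % at the last, so I treat the birth of D as a quick event and follow one number: the share of D in D plus X.

| flask | E | J | L | Z | remark | time |
|---|---|---|---|---|---|---|
| east | 0.20 M | 0.36 M | 0.40 M | 2 mM | run made earlier |  |
| south-west | 0.20 M | 0.36 M | 0.27 M | 2 mM | run made earlier |  |
| north | 0.20 M | 0.36 M | 0.60 M | 2 mM | run made earlier |  |
| west | 0.30 M | 0.36 M | 0.40 M | 2 mM | run made earlier |  |
| epsilon | 0.20 M | 0.360 M | 0.400 M | 2.0 mM | everything together in a closed stirred flask, run for 10 d | 10 d |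
| eta | 0.20 M (fed, over 10.0 d) | 0.360 M | 0.400 M | 2.0 mM | all but E at the start; E goes in evenly over 10.0 d, the run ends at 10 d | 10 d |
| gamma | 0.20 M | 0.360 M | 0.400 M (fed, over 10.0 d) | 2.0 mM | all but L at the start; L goes in evenly over 10.0 d, the run ends at 10 d | 10 d |
| theta | 0.20 M | 0.360 M | 0.400 M | 2.0 mM | a single well-mixed tank run continuously and read at steady state, 10 d in it on average |  |

| run | time / d | D / % | X / % |
|---|---|---|---|
| east | 0.833 | 44.5 | 7.6 |
| east | 1.25 | 40.5 | 9.3 |
| east | 1.67 | 38.5 | 11.5 |
| east | 3.00 | 31.2 | 19.8 |
| east | 4.00 | 27.5 | 23.8 |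
| east | 6.00 | 22.8 | 28.5 |
| east | 10.0 | 17.1 | 32.8 |
| south-west | 1.25 | 57.4 | 12.5 |
| south-west | 2.50 | 45.9 | 22.6 |
| south-west | 3.00 | 43.5 | 26.2 |
| south-west | 5.00 | 34.6 | 35.6 |
| south-west | 6.00 | 31.0 | 38.1 |
| south-west | 8.00 | 26.6 | 42.4 |
| north | 0.625 | 32.2 | 3.1 |
| north | 1.04 | 30.2 | 6.4 |
| north | 1.67 | 26.8 | 8.5 |
| north | 2.50 | 24.2 | 12.7 |
| north | 3.00 | 21.9 | 14.3 |
| north | 5.00 | 18.1 | 18.4 |
| north | 8.00 | 13.1 | 22.3 |
| west | 0.625 | 39.6 | 4.5 |
| west | 2.08 | 31.0 | 14.0 |
| west | 4.00 | 24.1 | 20.7 |
| west | 6.00 | 19.1 | 25.1 |
| west | 8.00 | 16.7 | 26.8 |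

(each reading ± 0.5 percentage points)

- the stated concentrations are those of everything mixed, before any reaction; amounts are the same in each set-up
- the numbers in the tables scatter by 0.5 percentage points (one standard deviation)
- the feed brings no volume worth counting
- the earlier runs were made in a closed, stirred flask

- the set-up with the highest share of D in all that became D or X, at the outlet or at the end ("none" if the first two lie within 2 percentage points) (epsilon / eta / gamma / theta / none)
- share of D in all that became D or X, at the outlet or at the end, epsilon
- share of D in all that became D or X, at the outlet or at the end, eta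
- share of D in all that became D or X, at the outlet or at the end, gamma
- share of D in all that became D or X, at the outlet or at the end, theta

I let that share start at one and fall exponentially towards a floor. Averaged over those two runs, it reads 61.8 % at 3.00 d and 44.7 % at 6.00 d, twice as late. The later loss over the earlier loss equals one plus the factor by which the excess over the floor shrinks per step, so that factor is 0.449. This gives 3.74 d, the relaxation time of the share, and a floor of 30.7 %. At 0.833 d, shorter than this time constant, the east run reads a share of 85.4 %, and the curve gives 86.2 %.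

The second time is the 10 d that D is given, and the ratio of the two is 2.67. In the closed flask epsilon the excess shrinks by the exponential of minus this ratio, 0.0693, so I reckon 35.5 %. In the tank theta, ages at the outlet spread exponentially around 10 d on average, so the factor is the reciprocal of one plus the ratio, 0.272, larger than the closed factor, and I reckon 49.6 %. I make no figure for eta and gamma, where a feed may spread the birth of D over the run, and of the two flasks I have reckoned I choose theta, which stands higher than epsilon.

The forecast also names theta, with 34.3 %, 39 %, 34.8 % and, above my tank figure, 55 %, on the ground that “D then goes to X with a clock that is the same in every run”.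

The simulated flasks give 34.5 % for epsilon, 35.6 % for eta, 34.6 % for gamma and 48.7 % for theta, so theta leads.

    E + J + Z → Z + D (k = 8.90 M⁻² min⁻¹)
    L + J + Z → Z + Q (k = 13.0 M⁻² min⁻¹)
    D ⇌ X (K = 2.40, k = 1.30 × 10⁻⁴ min⁻¹)

My tank figure lies 0.90 percentage points above the result, and for epsilon read at 2.5 d the same time constant and floor give 66.2 % against the simulated 66.6 %. In epsilon, the path from L to Q has done half of its turnover by 0.974 h. The path from D to X takes far longer, reaching that mark at 2.44 d.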